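**Retrosynthetic overview**
- Feature: the benzo ring of the indole (C3a, C4, C5, C6, C7, C7a) bears O at C4 and Br at C6. Seen as an aryl group attached through C3a, it is a 4-bromo-2-methoxyphenyl unit. One ortho carbon carries OMe (future C4) and the other is the only ortho C–H (future C7a), so a nitrogen arriving from C2 can close and rearomatise at one carbon only.
- Key disconnection N1–C7a: indole 15 is traced to the 2-azido-1,1-diarylethene 12 (loss of N2, 2H-azirine, vinyl nitrenoid, electrocyclisation). The pyrrole ring is the only ring made; the benzene and pyrimidine rings are bought.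
- 12 is traced to diaryl ketone 5 by a one-carbon homologation (sulfonium ylide epoxidation, azide opening at CH2, dehydration). 5 comes from 5-lithio-2,4-dimethoxypyrimidine and 4-bromo-2-methoxybenzaldehyde.
- After ring closure the dimethoxypyrimidine is unmasked to the uracil and converted to the 4-amino-2-bromopyrimidine (POBr3, then NH3 at C4'). The indole C4 methyl ether is cleaved last, so that a free phenol never sits next to a C4' bromide.

Key step: step 6

Assumption: step 5 is expected to give both alkene isomers of the vinyl azide. Both lose N2 to the same 2H-azirine 13, so they are not separated, and the E isomer (azide cis to the bromoanisole ring) is drawn as 12. The sp3 centres in 4, 8, 10, 11, 13 and 14 are racemic and none survives in the achiral target. Primed locants refer to the pyrimidine ring.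

Step 1
Reactants: 1 5-bromo-2,4-dimethoxypyrimidine; 2 4-bromo-2-methoxybenzaldehyde
Product: 4 (4-bromo-2-methoxyphenyl)(2,4-dimethoxypyrimidin-5-yl)methanol (racemic), via 5-lithio-2,4-dimethoxypyrimidine 3 (not isolated)
Conditions: n-BuLi (1.0 equiv), THF, −78 °C; then 2, −78 to −20 °C; H2O quench
Reagents that add atoms: none
Why: Bromine–lithium exchange at C5' is fast at −78 °C, and the 1,2-addition of the aryllithium to the aldehyde should be much faster than exchange with the aryl bromide of 2; the carbinol centre forms as a racemate and is erased in step 2.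

Step 2
Reactants: 4 (4-bromo-2-methoxyphenyl)(2,4-dimethoxypyrimidin-5-yl)methanol
Product: 5 (4-bromo-2-methoxyphenyl)(2,4-dimethoxypyrimidin-5-yl)methanone
Conditions: Dess–Martin periodinane, CH2Cl2, rt
Reagents that add atoms: none
Why: Dess–Martin oxidation of a secondary diaryl carbinol is mild enough to leave the aryl bromide and the methoxypyrimidine untouched, and the product cannot enolise.

Step 3
Reactants: 5 (4-bromo-2-methoxyphenyl)(2,4-dimethoxypyrimidin-5-yl)methanone; 6 trimethylsulfonium iodide
Product: 8 2-(4-bromo-2-methoxyphenyl)-2-(2,4-dimethoxypyrimidin-5-yl)oxirane (racemic), via dimethylsulfonium methylide 7 (not isolated)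
Conditions: 6, NaH, DMSO–THF, 0 °C; then 5, 0 °C to rt; crude epoxide carried on without silica gel
Reagents that add atoms: trimethylsulfonium iodide, C[S+](C)C.[I-]
Why: In this Corey–Chaykovsky epoxidation the unstabilised sulfonium ylide should add irreversibly to the carbonyl carbon of the non-enolisable ketone, not to the vinylogous C6' of the acylpyrimidine, and the betaine then closes with loss of Me2S; the quaternary centre forms as a racemate and is lost in step 5.

Step 4
Reactants: 8 2-(4-bromo-2-methoxyphenyl)-2-(2,4-dimethoxypyrimidin-5-yl)oxirane; 9 sodium azide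
Product: 10 2-azido-1-(4-bromo-2-methoxyphenyl)-1-(2,4-dimethoxypyrimidin-5-yl)ethan-1-ol (racemic)
Conditions: NaN3, NH4Cl, DMF–H2O, 65 °C
Reagents that add atoms: sodium azide, [N-]=[N+]=[N-].[Na+]
Why: SN2 opening of a 2,2-disubstituted epoxide by azide in a near-neutral buffer should occur at the CH2 terminus, because the fully substituted diaryl carbon is closed to backside attack and no acid strong enough to ionise it is present; the carbinol centre is untouched and stays racemic.

Step 5
Reactants: 10 2-azido-1-(4-bromo-2-methoxyphenyl)-1-(2,4-dimethoxypyrimidin-5-yl)ethan-1-ol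
Product: 12 5-[(E)-2-azido-1-(4-bromo-2-methoxyphenyl)ethenyl]-2,4-dimethoxypyrimidine, via tertiary mesylate 11 (not isolated)
Conditions: MsCl, Et3N (excess), CH2Cl2, 0 °C to rt, light excluded
Reagents that add atoms: none
Why: Mesylation of the tertiary, doubly benzylic alcohol gives an ester that should ionise at once and lose a proton to Et3N (E1-type dehydration); the CH2N3 group holds the only beta-hydrogens, so one constitution alone can form, and the basic medium spares the acid-sensitive vinyl azide.

Step 6
Reactants: 12 5-[(E)-2-azido-1-(4-bromo-2-methoxyphenyl)ethenyl]-2,4-dimethoxypyrimidine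
Product: 15 6-bromo-3-(2,4-dimethoxypyrimidin-5-yl)-4-methoxy-1H-indole, via 2H-azirine 13 (not isolated), via 7aH-indole 14 (not isolated)
Conditions: Rh2(O2CC3F7)4 (5 mol %), 4 Å MS, toluene, 60 to 90 °C
Reagents that add atoms: none
Why: Warming 12 with the Lewis-acidic Rh2(O2CC3F7)4 drives off N2 and gives the racemic 2H-azirine 13, whose C2–N bond opens reversibly to a rhodium-bound vinyl nitrene, so that both alkene isomers of 12 drain into one reactive species. Its electron-poor nitrogen bonds to the free ortho carbon of the 4-bromo-2-methoxyphenyl ring in a four-electron electrocyclisation over five atoms (N1, C2, C3, C3a, C7a; formally 5-endo-trig), which makes the N1–C7a bond, closes the pyrrole ring and gives 7aH-indole 14; a suprafacial 1,5-hydrogen shift from C7a to N1 then restores the benzene ring. The closest known reactions are the Hemetsberger-type conversion of beta-aryl vinyl azides into indoles under Rh2(O2CR)4 catalysis and the thermal or metal-catalysed isomerisation of 2,2-diaryl-2H-azirines to 3-arylindoles. No stereocentre remains, since those of 13 and 14 are lost on ring opening and on rearomatisation. Two selectivities are needed: between the aryl groups the electrophilic nitrenoid should choose the pi-rich anisole ring over the pi-poor C6'–H of the pyrimidine, and within the anisole ring the other ortho carbon bears OMe, so that attack there cannot rearomatise and should revert, which leaves the 4-methoxy-6-bromo pattern as the only outcome. The catalyst is used so that closure can outrun the 1,2-hydrogen shift of the C2–H nitrene, which plain pyrolysis at higher temperature would favour.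

Step 7
Reactants: 15 6-bromo-3-(2,4-dimethoxypyrimidin-5-yl)-4-methoxy-1H-indole
Product: 16 5-(6-bromo-4-methoxy-1H-indol-3-yl)pyrimidine-2,4(1H,3H)-dione
Conditions: 4 M aq HCl–MeOH, reflux
Reagents that add atoms: water, O
Why: Acid hydrolysis of the two imidate-type ethers of an N-protonated 2,4-dialkoxypyrimidine is the standard unmasking of a uracil, and it runs under conditions that should not touch an aryl methyl ether, an aryl bromide or a 3-arylindole.

Step 8
Reactants: 16 5-(6-bromo-4-methoxy-1H-indol-3-yl)pyrimidine-2,4(1H,3H)-dione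
Product: 17 6-bromo-3-(2,4-dibromopyrimidin-5-yl)-4-methoxy-1H-indole
Conditions: POBr3 (4 equiv), PhNMe2 (2 equiv), toluene, 100 °C; ice-water quench
Reagents that add atoms: phosphorus oxybromide, O=P(Br)(Br)Br
Why: Deoxybromination of both lactam units (O-phosphorylation, then addition–elimination by bromide) is the standard route from uracils to 2,4-dihalopyrimidines; PhNMe2 buffers the acid so that the indole, already deactivated by its C3 substituent, and the methyl ether should stay intact.

Step 9
Reactants: 17 6-bromo-3-(2,4-dibromopyrimidin-5-yl)-4-methoxy-1H-indole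
Product: 18 2-bromo-5-(6-bromo-4-methoxy-1H-indol-3-yl)pyrimidin-4-amine
Conditions: NH3 (2 M in 2-propanol, excess), THF, sealed tube, rt to 45 °C
Reagents that add atoms: ammonia, N
Why: In this SNAr reaction C4' of a 2,4-dihalopyrimidine is the more electrophilic carbon (its Meisenheimer adduct puts the charge on both ring nitrogens) and the small NH3 can reach it past the indolyl group; the first amino group then deactivates the ring, so C2'–Br and the aryl bromide should remain.

Step 10
Reactants: 18 2-bromo-5-(6-bromo-4-methoxy-1H-indol-3-yl)pyrimidin-4-amine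
Product: 19 3-(4-amino-2-bromopyrimidin-5-yl)-6-bromo-1H-indol-4-ol
Conditions: BBr3 (5 equiv), CH2Cl2, −78 °C to rt; then ice-water, work-up under argon
Reagents that add atoms: none
Why: In this Lewis-acid ether cleavage the excess BBr3 saturates the basic nitrogens and binds the ether oxygen, and bromide removes the methyl group by SN2; neither C–Br bond reacts, and C4' now carries NH2, a poor leaving group, so the liberated phenol should not close onto it.

**Compound list**
1 | 5-bromo-2,4-dimethoxypyrimidine | COc1ncc(Br)c(OC)n1 | starting material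
2 | 4-bromo-2-methoxybenzaldehyde | COc1cc(Br)ccc1C=O | starting material
3 | 5-lithio-2,4-dimethoxypyrimidine | [Li]c1cnc(OC)nc1OC | intermediate
4 | (4-bromo-2-methoxyphenyl)(2,4-dimethoxypyrimidin-5-yl)methanol (racemic) | COc1cc(Br)ccc1C(O)c1cnc(OC)nc1OC | intermediate
5 | (4-bromo-2-methoxyphenyl)(2,4-dimethoxypyrimidin-5-yl)methanone | COc1cc(Br)ccc1C(=O)c1cnc(OC)nc1OC | intermediate
6 | trimethylsulfonium iodide | C[S+](C)C.[I-] | starting material
7 | dimethylsulfonium methylide | C[S+](C)[CH2-] | intermediate
8 | 2-(4-bromo-2-methoxyphenyl)-2-(2,4-dimethoxypyrimidin-5-yl)oxirane (racemic) | COc1cc(Br)ccc1C1(CO1)c1cnc(OC)nc1OC | intermediate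
9 | sodium azide | [N-]=[N+]=[N-].[Na+] | starting material
10 | 2-azido-1-(4-bromo-2-methoxyphenyl)-1-(2,4-dimethoxypyrimidin-5-yl)ethan-1-ol (racemic) | COc1cc(Br)ccc1C(O)(CN=[N+]=[N-])c1cnc(OC)nc1OC | intermediate
11 | 2-azido-1-(4-bromo-2-methoxyphenyl)-1-(2,4-dimethoxypyrimidin-5-yl)ethyl methanesulfonate (racemic) | COc1cc(Br)ccc1C(CN=[N+]=[N-])(OS(C)(=O)=O)c1cnc(OC)nc1OC | intermediate
12 | 5-[(E)-2-azido-1-(4-bromo-2-methoxyphenyl)ethenyl]-2,4-dimethoxypyrimidine | [N-]=[N+]=N/C=C(\c1ccc(Br)cc1OC)c1cnc(OC)nc1OC | intermediate
13 | 5-[2-(4-bromo-2-methoxyphenyl)-2H-azirin-2-yl]-2,4-dimethoxypyrimidine (racemic) | COc1cc(Br)ccc1C1(C=N1)c1cnc(OC)nc1OC | intermediate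
14 | 6-bromo-3-(2,4-dimethoxypyrimidin-5-yl)-4-methoxy-7aH-indole (racemic) | COC1=CC(Br)=CC2N=CC(c3cnc(OC)nc3OC)=C12 | intermediate
15 | 6-bromo-3-(2,4-dimethoxypyrimidin-5-yl)-4-methoxy-1H-indole | COc1ncc(-c2c[nH]c3cc(Br)cc(OC)c23)c(OC)n1 | intermediate
16 | 5-(6-bromo-4-methoxy-1H-indol-3-yl)pyrimidine-2,4(1H,3H)-dione | COc1cc(Br)cc2[nH]cc(-c3c[nH]c(=O)[nH]c3=O)c12 | intermediate
17 | 6-bromo-3-(2,4-dibromopyrimidin-5-yl)-4-methoxy-1H-indole | COc1cc(Br)cc2[nH]cc(-c3cnc(Br)nc3Br)c12 | intermediate
18 | 2-bromo-5-(6-bromo-4-methoxy-1H-indol-3-yl)pyrimidin-4-amine | COc1cc(Br)cc2[nH]cc(-c3cnc(Br)nc3N)c12 | intermediate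
19 | 3-(4-amino-2-bromopyrimidin-5-yl)-6-bromo-1H-indol-4-ol | Nc1nc(Br)ncc1-c1c[nH]c2cc(Br)cc(O)c12 | target

**Total step count:** 10. **Longest linear sequence:** 10 steps (from 1 or 2 to 19).

**Steps most likely to fail**

Step 6. Three processes could defeat the closure:
- a 1,2-hydrogen shift of the C2–H nitrene, which isomerises it to a nitrile;
- inhibition of the catalyst by coordination of the pyrimidine nitrogens at the axial rhodium sites;
- competing closure onto the pyrimidine ring.

The fallback sets out from 1 and rejoins the route at 15; it makes the C3–C5' bond by Suzuki–Miyaura coupling on a preformed indole. Compound 1 is lithiated to 3 as in step 1 and quenched with triisopropyl borate and dilute HCl to give (2,4-dimethoxypyrimidin-5-yl)boronic acid F1. Purchased 6-bromo-4-methoxy-1H-indole F2 is iodinated at C3 with N-iodosuccinimide in DMF to 6-bromo-3-iodo-4-methoxy-1H-indole F3. Treatment with Boc2O and DMAP converts this to tert-butyl 6-bromo-3-iodo-4-methoxyindole-1-carboxylate F4. Coupling of F1 and F4 with Pd(PPh3)4 and Na2CO3 in DME–H2O at 70 °C, where zerovalent palladium should insert into the carbon–iodine bond ahead of the carbon–bromine bond, gives tert-butyl 6-bromo-3-(2,4-dimethoxypyrimidin-5-yl)-4-methoxyindole-1-carboxylate F5. TFA in CH2Cl2 then removes the carbamate and delivers 15.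

Step 8. Three processes are of concern:
- degradation or ring bromination of the unprotected, electron-rich indole in hot POBr3 and HBr;
- premature loss of the methyl ether, followed by closure of the oxygen onto C4';
- incomplete exchange of the second carbonyl.

The fallback sets out from 16 and rejoins at 18; it uses chlorine as a placeholder and installs bromine late. POCl3 with PhNMe2 in toluene gives 6-bromo-3-(2,4-dichloropyrimidin-5-yl)-4-methoxy-1H-indole F6. Ammonia in 2-propanol–THF substitutes C4' to give 2-chloro-5-(6-bromo-4-methoxy-1H-indol-3-yl)pyrimidin-4-amine F7. A silyl-mediated halogen exchange with TMSBr in hot propionitrile then converts C2'–Cl into C2'–Br and delivers 18.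

Step 9. Crowding of C4' by the neighbouring 4-methoxyindolyl group could erode site selectivity (attack at C2') or lead to double substitution. The fallback sets out from 16 and rejoins at 18; it fixes the nitrogen at C4' before any halogen is present. P4S10 in pyridine thionates the amide-type C4' carbonyl in preference to the urea-type C2' carbonyl, giving 5-(6-bromo-4-methoxy-1H-indol-3-yl)-4-thioxo-3,4-dihydropyrimidin-2(1H)-one F8. Ammonia in a sealed tube at 100 °C replaces sulfur by addition–elimination to give the cytosine 4-amino-5-(6-bromo-4-methoxy-1H-indol-3-yl)pyrimidin-2(1H)-one F9. POBr3 then converts the single remaining lactam into C2'–Br and delivers 18.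

**Further compounds**
F1 | step 6 | (2,4-dimethoxypyrimidin-5-yl)boronic acid | COc1ncc(B(O)O)c(OC)n1
F2 | step 6 | 6-bromo-4-methoxy-1H-indole (purchased) | COc1cc(Br)cc2[nH]ccc12
F3 | step 6 | 6-bromo-3-iodo-4-methoxy-1H-indole | COc1cc(Br)cc2[nH]cc(I)c12
F4 | step 6 | tert-butyl 6-bromo-3-iodo-4-methoxyindole-1-carboxylate | COc1cc(Br)cc2c1c(I)cn2C(=O)OC(C)(C)C
F5 | step 6 | tert-butyl 6-bromo-3-(2,4-dimethoxypyrimidin-5-yl)-4-methoxyindole-1-carboxylate | COc1ncc(-c2cn(C(=O)OC(C)(C)C)c3cc(Br)cc(OC)c23)c(OC)n1
F6 | step 8 | 6-bromo-3-(2,4-dichloropyrimidin-5-yl)-4-methoxy-1H-indole | COc1cc(Br)cc2[nH]cc(-c3cnc(Cl)nc3Cl)c12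
F7 | step 8 | 2-chloro-5-(6-bromo-4-methoxy-1H-indol-3-yl)pyrimidin-4-amine | COc1cc(Br)cc2[nH]cc(-c3cnc(Cl)nc3N)c12
F8 | step 9 | 5-(6-bromo-4-methoxy-1H-indol-3-yl)-4-thioxo-3,4-dihydropyrimidin-2(1H)-one | COc1cc(Br)cc2[nH]cc(-c3c[nH]c(=O)[nH]c3=S)c12
F9 | step 9 | 4-amino-5-(6-bromo-4-methoxy-1H-indol-3-yl)pyrimidin-2(1H)-one | COc1cc(Br)cc2[nH]cc(-c3c[nH]c(=O)nc3N)c12
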